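**Assumption:** the target (3,5,3',5'-tetrahydroxy-7,8,4'-trimethoxyflavone) has no stereocentre, so no enantiocontrol is needed; the racemic stereocentres in the unisolated intermediates 7 and 8 are erased on dehydration.

## Retrosynthetic overview

1. Target ⇐ chelation-controlled cleavage of the single peri (C5) methyl ether of a 5,7,8-trimethoxyflavonol.
2. Ring C (O1–C2, then C2=C3) ⇐ cyclodehydration of a 2-hydroxy-1,3-diketone, whose C2–C3 bond comes from adding the acyl anion (Breslow intermediate) of the ring B aldehyde to the aldehyde carbon of a ring A arylglyoxal.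
3. Ring A arylglyoxal ⇐ Riley oxidation of 2'-hydroxy-3',4',6'-trimethoxyacetophenone ⇐ Friedel–Crafts acylation with ortho-demethylation of 1,2,3,5-tetramethoxybenzene.
4. Ring B aldehyde ⇐ para-selective O-methylation of 3,4,5-trihydroxybenzaldehyde.
5. Ring order: rings A and B are bought as arenes; ring C is the only ring formed, in the coupling step.

## Route

**Step 1**
Reactants: 1 1,2,3,5-tetramethoxybenzene
Product: 3 1-(2-hydroxy-3,4,6-trimethoxyphenyl)ethan-1-one, via 2',3',4',6'-tetramethoxyacetophenone 2 (not isolated)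
Conditions: AcCl (1.2 equiv), AlCl3 (2.5 equiv), Et2O, 0 °C → reflux; then ice/1 M HCl
Reagents that add atoms: acetyl chloride, CC(=O)Cl
Why: Friedel–Crafts acylation at the only free (symmetry-equivalent) ring position, then AlCl3 chelated to the new ketone cleaves the ortho methyl ether that is buttressed by a neighbouring OMe, leaving the unflanked ortho OMe intact.

**Step 2**
Reactants: 3 1-(2-hydroxy-3,4,6-trimethoxyphenyl)ethan-1-one
Product: 4 2-(2-hydroxy-3,4,6-trimethoxyphenyl)-2-oxoacetaldehyde (crude hydrate dried by toluene azeotrope before use)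
Conditions: SeO2 (1.3 equiv), 1,4-dioxane/H2O (30:1), 100 °C; filter, toluene azeotrope
Reagents that add atoms: selenium dioxide, O=[Se]=O
Why: Riley oxidation of the aryl methyl ketone to the arylglyoxal; SeO2 attacks the enol and does not substitute the electron-rich ring as halogen-based Kornblum conditions would.

**Step 3**
Reactants: 5 3,4,5-trihydroxybenzaldehyde
Product: 6 3,5-dihydroxy-4-methoxybenzaldehyde
Conditions: MeI (1.1 equiv), NaHCO3 (1.5 equiv), degassed DMF, 40 °C, N2
Reagents that add atoms: iodomethane, CI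
Why: Williamson O-methylation under bicarbonate control; only the 4-OH, para to the formyl group and the most acidic, is ionised, so it is alkylated selectively.

**Step 4**
Reactants: 4 2-(2-hydroxy-3,4,6-trimethoxyphenyl)-2-oxoacetaldehyde; 6 3,5-dihydroxy-4-methoxybenzaldehyde
Product: 9 2-(3,5-dihydroxy-4-methoxyphenyl)-3-hydroxy-5,7,8-trimethoxy-4H-chromen-4-one, via 2-hydroxy-1,3-diketone 7 (not isolated), via 2,3-dihydroxyflavanone hemiketal 8 (not isolated)
Conditions: 6 (1.5 equiv), 2-(pentafluorophenyl)-6,7-dihydro-5H-pyrrolo[2,1-c][1,2,4]triazol-2-ium tetrafluoroborate (20 mol%), i-Pr2NEt (30 mol%), 4 Å MS, THF, 40 °C, argon, 4 added over 4 h; then TsOH·H2O (0.5 equiv), 60 °C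
Reagents that add atoms: none
Why: Proposed new method: the carbene adds to the unhindered aldehyde 6 to give a Breslow intermediate (acyl anion equivalent) that attacks the far more electrophilic, slowly fed glyoxal CHO of 4 rather than a second molecule of 6 (whose homo-benzoin is reversible under carbene catalysis), joining two carbonyl carbons as 2-hydroxy-1,3-diketone 7; the ring A 2-OH then adds to the ring B ketone (8) and acid-finished loss of water gives the aromatic 3-hydroxychromone irreversibly; the closest known reactions are the triazolium-catalysed chemoselective cross-benzoin of aryl aldehydes onto activated carbonyl acceptors such as α-keto esters and the acid cyclodehydration of 2-hydroxyaryl 1,3-diketones in Baker–Venkataraman flavone syntheses.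

**Step 5**
Reactants: 9 2-(3,5-dihydroxy-4-methoxyphenyl)-3-hydroxy-5,7,8-trimethoxy-4H-chromen-4-one
Product: 10 2-(3,5-dihydroxy-4-methoxyphenyl)-3,5-dihydroxy-7,8-dimethoxy-4H-chromen-4-one (target)
Conditions: BCl3 (1 M in CH2Cl2, 6 equiv), CH2Cl2, −78 → 0 °C; then MeOH, 1 M HCl
Reagents that add atoms: none
Why: Chelation-controlled Lewis-acid ether cleavage; boron bridges the C4 carbonyl and the peri 5-OMe oxygen so chloride removes only that methyl group, while the unchelated 7-, 8- and 4'-methyl ethers are inert to BCl3 at or below 0 °C.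

## Compound list

1 | 1,2,3,5-tetramethoxybenzene | COc1cc(OC)c(OC)c(OC)c1 | starting material
2 | 1-(2,3,4,6-tetramethoxyphenyl)ethan-1-one | CC(=O)c1c(OC)cc(OC)c(OC)c1OC | intermediate (not isolated)
3 | 1-(2-hydroxy-3,4,6-trimethoxyphenyl)ethan-1-one | CC(=O)c1c(OC)cc(OC)c(OC)c1O | intermediate
4 | 2-(2-hydroxy-3,4,6-trimethoxyphenyl)-2-oxoacetaldehyde | O=CC(=O)c1c(OC)cc(OC)c(OC)c1O | intermediate
5 | 3,4,5-trihydroxybenzaldehyde | O=Cc1cc(O)c(O)c(O)c1 | starting material
6 | 3,5-dihydroxy-4-methoxybenzaldehyde | COc1c(O)cc(C=O)cc1O | intermediate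
7 | 1-(3,5-dihydroxy-4-methoxyphenyl)-2-hydroxy-3-(2-hydroxy-3,4,6-trimethoxyphenyl)propane-1,3-dione (racemic) | COc1cc(OC)c(C(=O)C(O)C(=O)c2cc(O)c(OC)c(O)c2)c(O)c1OC | intermediate (not isolated)
8 | 2-(3,5-dihydroxy-4-methoxyphenyl)-2,3-dihydroxy-5,7,8-trimethoxychroman-4-one (racemic, diastereomer mixture) | COc1cc(OC)c2C(=O)C(O)C(O)(c3cc(O)c(OC)c(O)c3)Oc2c1OC | intermediate (not isolated)
9 | 2-(3,5-dihydroxy-4-methoxyphenyl)-3-hydroxy-5,7,8-trimethoxy-4H-chromen-4-one | COc1cc(OC)c2c(=O)c(O)c(-c3cc(O)c(OC)c(O)c3)oc2c1OC | intermediate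
10 | 2-(3,5-dihydroxy-4-methoxyphenyl)-3,5-dihydroxy-7,8-dimethoxy-4H-chromen-4-one (achiral) | COc1cc(O)c2c(=O)c(O)c(-c3cc(O)c(OC)c(O)c3)oc2c1OC | target

## Step count

Total steps: 5. Longest linear sequence: 4 (steps 1, 2, 4, 5).

## Steps most likely to fail, with fallbacks

**Step 4 (carbene-catalysed cross-benzoin and cyclodehydration).** The risks are isomerisation of the ortho-hydroxy glyoxal 4 (through its lactol) to the hydroxymandelate lactone, carbene-mediated internal redox of 4, homo-benzoin of 6, and air oxidation of 7. The fallback sets out from 6 and 3 and returns at 9. Benzylate 6 (BnBr, K2CO3, DMF, 60 °C) to 3,5-bis(benzyloxy)-4-methoxybenzaldehyde F1. Condense F1 with 3 in a Claisen–Schmidt reaction (KOH, EtOH, rt) to (E)-3-[3,5-bis(benzyloxy)-4-methoxyphenyl]-1-(2-hydroxy-3,4,6-trimethoxyphenyl)prop-2-en-1-one F2. Cyclise oxidatively by the Algar–Flynn–Oyamada reaction (30% H2O2, NaOH, MeOH, 0 °C → rt) to 2-[3,5-bis(benzyloxy)-4-methoxyphenyl]-3-hydroxy-5,7,8-trimethoxy-4H-chromen-4-one F3; aurone formation is the known competitor for 6'-methoxychalcones. Hydrogenolysis (H2, 1 atm, Pd/C, EtOAc/MeOH, rt), which leaves the flavonol C2=C3 bond untouched, gives 9.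

**Step 5 (selective 5-O-demethylation in the presence of three free hydroxyls).** The risks are competing cleavage of the 4'-OMe flanked by two borylated phenols or of the 8-OMe, and slow reaction because the 3-OH already chelates the C4 carbonyl. The fallback sets out from 9 and returns at 10. Peracetylate (Ac2O, pyridine, cat. DMAP, rt) to 2-[3,5-bis(acetyloxy)-4-methoxyphenyl]-5,7,8-trimethoxy-4-oxo-4H-chromen-3-yl acetate F4. With every hydroxyl masked, the C4=O/5-OMe pair is the only chelation site, so BCl3 (2 equiv, CH2Cl2, −40 → 0 °C) gives 2-[3,5-bis(acetyloxy)-4-methoxyphenyl]-5-hydroxy-7,8-dimethoxy-4-oxo-4H-chromen-3-yl acetate F5. Methanolysis (K2CO3, MeOH, rt, argon) removes the three acetates and gives 10.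

**Step 2 (Riley oxidation of an electron-rich phenolic acetophenone).** The risks are over-oxidation to the keto acid, ring oxidation, and selenium-containing by-products. The fallback sets out from 1 and returns at 4. Acylate 1 with dichloroacetyl chloride (AlCl3, Et2O, 0 °C → rt), with the same chelation-controlled ortho-demethylation as in step 1, to 2,2-dichloro-1-(2-hydroxy-3,4,6-trimethoxyphenyl)ethan-1-one F6. Hydrolysis of the geminal dichloride (NaOAc, EtOH/H2O, reflux) gives 4.

## Further compounds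

F1 | step 4 | 3,5-bis(benzyloxy)-4-methoxybenzaldehyde | COc1c(OCc2ccccc2)cc(C=O)cc1OCc1ccccc1
F2 | step 4 | (E)-3-[3,5-bis(benzyloxy)-4-methoxyphenyl]-1-(2-hydroxy-3,4,6-trimethoxyphenyl)prop-2-en-1-one | COc1cc(OC)c(C(=O)/C=C/c2cc(OCc3ccccc3)c(OC)c(OCc3ccccc3)c2)c(O)c1OC
F3 | step 4 | 2-[3,5-bis(benzyloxy)-4-methoxyphenyl]-3-hydroxy-5,7,8-trimethoxy-4H-chromen-4-one | COc1cc(OC)c2c(=O)c(O)c(-c3cc(OCc4ccccc4)c(OC)c(OCc4ccccc4)c3)oc2c1OC
F4 | step 5 | 2-[3,5-bis(acetyloxy)-4-methoxyphenyl]-5,7,8-trimethoxy-4-oxo-4H-chromen-3-yl acetate | COc1cc(OC)c2c(=O)c(OC(C)=O)c(-c3cc(OC(C)=O)c(OC)c(OC(C)=O)c3)oc2c1OC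
F5 | step 5 | 2-[3,5-bis(acetyloxy)-4-methoxyphenyl]-5-hydroxy-7,8-dimethoxy-4-oxo-4H-chromen-3-yl acetate | COc1cc(O)c2c(=O)c(OC(C)=O)c(-c3cc(OC(C)=O)c(OC)c(OC(C)=O)c3)oc2c1OC
F6 | step 2 | 2,2-dichloro-1-(2-hydroxy-3,4,6-trimethoxyphenyl)ethan-1-one | O=C(C(Cl)Cl)c1c(OC)cc(OC)c(OC)c1O
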